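Start at the first seconds, where substrate meets free catalyst, with the charges and the questions in front of you.

in all of them: free catalyst 0.50 mM

| charge | substrate | time | remark |
|---|---|---|---|
| teal | 0.50 M (fed, over 1.00 d) | 2.0 d | a stirred flask in which substrate is dosed at a steady rate over 1.00 d without added volume, worked up at 2.0 d |
| ochre | 0.50 M |  | a single well-mixed tank run continuously and read at steady state, 2.0 d in it on average |
| grey | 0.50 M | 2.0 d | a closed flask charged with all of it at once and left for 2.0 d |

1. the set-up with the highest amount of product at the outlet or at the end, in percent of the substrate put in ("none" if the first two lie within 2 percentage points) (teal / ochre / grey / none)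
2. amount of product at the outlet or at the end, in percent of the substrate put in, teal
3. amount of product at the outlet or at the end, in percent of the substrate put in, ochre
4. amount of product at the outlet or at the end, in percent of the substrate put in, grey

- a species is counted by the substrate in it: one resting dimer counts as two
- a step written with two of one species runs at k times the square of its concentration and takes two of it each time
- the stated concentrations are those of everything mixed, before any reaction; amounts are the same in each set-up
- the feed brings no volume worth counting
- run time (teal): 2.0 d

    substrate + free catalyst ⇌ catalyst intermediate (K1 = 6.2 M⁻¹, k1 = 41000 M⁻¹ h⁻¹)
    catalyst intermediate ⇌ free catalyst + product (K2 = 0.070 M, k2 = 160 h⁻¹)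
    catalyst intermediate + catalyst intermediate ⇌ resting dimer (K3 = 1600 M⁻¹, k3 = 580 M⁻¹ h⁻¹)

Draw the product curve of grey, the closed flask, by hand. Substrate stands in such excess over free catalyst that binding is pseudo-first-order at 20500 h⁻¹, while catalyst intermediate falls back to substrate at 6610 h⁻¹ and goes on to product at 160 h⁻¹. So within about 0.132 s reckon catalyst intermediate at 75.2% of the catalyst, a share for the start that leaves the resting dimer out, and let the product fraction set off with slope 0.120 h⁻¹.

Now find the level. Each turn of the cycle returns the catalyst, so at the end of the curve [product]/[substrate] equals the product of the cycle's two equilibrium constants, 0.434, and the catalyst forms, holding at most 0.100% of the charge, are a correction to be dropped. Call the equilibrium share the fraction of the substrate charged that stands as product at that ratio: it is 30.3%.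

The straight start meets this level at the knee, 2.52 h, reckoned without the resting dimer, and grey has 2.0 d, so expect grey at the equilibrium share. Teal, dosed over 1.00 d, should trail the equilibrium share of what has gone in by one knee, giving 27.1% at the end of the feed, and then has 24.0 h to reach the same level. Compute just the correction for ochre, the tank, with 2.0 d in it on average: taking one knee as the time constant of the approach to the level, reckon it short by 1.5 percentage points, so expect it at 28.8%. Teal and grey should then tie above ochre, so commit to none for best.

The forecast gives teal 30.2%, ochre 28.5%, grey 30.2% and best none, on the ground that “relaxation takes a few hours”, and its tank lies 0.30 points below mine.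

The simulation gives teal 30.2%, ochre 28.5%, grey 30.2%, best none.

In grey the slowest mode of the whole flask has a half-life of 2.05 h at 2.00 d, and product there reads 30.2% against the equilibrium share of 30.3%. Over the 24.0 h after its feed, teal, the dosed flask, goes from 26.8% to 30.2%. For the grey flask read at 30 h, the equilibrium share gives 30.3%, and the computed neighbour stands at 30.2%.

The numbers belong to no real substance; the run is a simulation.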